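(The runs come from a simulation from invented constants; the scatter is artificial.)

The oak run, at 2.3 mM of G, is the neighbour to reason from. Its L scatters around 5.65% of the charge and its G around 1.93%, with no clear drift, so you can read oak as exchange in balance. If you count D as small there, the rest is Z, 92.4%. Each L has freed one X and each Z two, which gives cX near 4.38 mM. From these readings you get B = 71.7 mM, the product cX·cZ/cL, an apparent equilibrium constant while Q is held, and it carries their scatter.

| flask | G | J | remark | time |
|---|---|---|---|---|
| oak | 2.3 mM (in portions, 2) | 1.3 mM (held) | run made earlier; portions every 30 h |  |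
| larch | 24 mM (in portions, 2) | 1.3 mM (held) | run made earlier; portions every 30 h |  |
| theta | 2.0 mM (in portions, 2) | 1.3 mM (held) | the portions of G follow each other after 30 h, the first at the start | 25 d |
| epsilon | 6.0 mM (in portions, 2) | 1.3 mM (held) | the portions of G follow each other after 30 h, the first at the start | 25 d |
| alpha | 20 mM (in portions, 2) | 1.3 mM (held) | the portions of G follow each other after 30 h, the first at the start | 25 d |

- oak (time / d: L / %, G / %): 6.00: 6.8, 1.9; 12.0: 4.9, 2.4; 20.0: 6.0, 1.6; 25.0: 4.9, 1.8
- larch (time / d: L / %, G / %): 3.00: 8.2, 12.9; 8.00: 5.0, 6.0; 15.0: 2.8, 4.0; 25.0: 2.8, 2.0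

(standard deviation of a reading: 0.5 percentage points)

- in percentages every species weighs as the G in it: one D counts as two
- at the start none of Q is dissolved
- what may be going on: G + Q <-> X + L; L + Q <-> X + Z; G + L -> D; J <-> Q
- "hardly changes" means that all values lie within two and a half points (for a concentration: within two and a half percent of the largest)

1. [L] at the end for theta, epsilon, alpha, in this order
2. the course of these numbers from the first flask to the last (rises all the way / falls, then rises / falls all the way / hardly changes / rises, then falls)

Bracket epsilon, the middle flask. For the upper bound, suppose no D forms. Taking cZ as the charge and cX as twice that gives cL = 1.00 mM. Putting that back gives 0.766 mM, and going round again gives 0.820 mM.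

For the lower end, which is an estimate and no strict bound, use larch, whose last readings give cL = 0.672 mM and cG = 0.480 mM. Each D also frees one X, so B and this balance give cZ = 2.92 mM, which leaves a D share of 83.0%. G + L to D is second order, so I let the odds of D go with the charge, a rough rule. That gives epsilon a D share of 55.0%, and two rounds give cL = 0.266 mM, then 0.230 mM.

The forecast gives 0.095 mM, 0.42 mM and 0.6 mM, a course that rises all the way, and notes: “The percentage falls at high charge, but concentration still rises”. Its epsilon value lies inside my bracket of 0.230 mM to 0.820 mM, which is a range and not its number.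

The flasks give 0.0998 mM, 0.408 mM and 0.563 mM, a course that rises all the way, with epsilon inside the bracket.

    G + Q ⇌ X + L (K = 12.0, k = 35.0 M⁻¹ h⁻¹)
    L + Q ⇌ X + Z (K = 46.0, k = 50.0 M⁻¹ h⁻¹)
    G + L → D (k = 6.60 M⁻¹ h⁻¹)
    J ⇌ Q, rate k4*(csat - [Q]) (kL = 4.00 h⁻¹)

In theta, L has a half-life of 0.44 d at the end by the forward L + Q step alone, short against the 25 d of the run. In epsilon, cX of 7.89 mM and cZ of 3.19 mM at the end, multiplied and divided by B, give cL = 0.351 mM beside the 0.408 mM that stands there. In alpha, cX of 13.9 mM and cZ of 2.58 mM give 0.500 mM beside 0.563 mM.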